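**Plan**

- The central ring is numbered as in the target SMILES: C1 carries the (S)-3-hydroxybutanoyloxy group, C2 OH, C3 aryl, C4 the 3-phenylpropanoyloxy group, C5 OH, C6 aryl. The retrosynthesis first cuts the two ester acyl–O bonds at C1 and C4, then the ring bonds C4–C5 and C6–C1.
- Feature that allows this: C1 and C4 are para, both oxygenated, and each sits between an aryl-bearing carbon and an oxygen-bearing carbon. The ring is therefore a reduced 2,5-dialkoxy-3,6-diaryl-1,4-quinone, which splits into a four-carbon C1–C2–C3–C4 piece (an aryl ethoxy cyclobutenedione) and a two-carbon C5–C6 piece (an aryl ynol ether).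
- Both pieces come from one aryl iodide: the C3–aryl bond by aryllithium addition to diethyl squarate, the C6–aryl bond by Negishi coupling of ethoxyethynylzinc chloride.
- Forward: the cobalt-mediated union of dione 5 and ynol ether 9 closes the central ring (the only ring made) as quinone 12. The ethoxy groups are then exchanged for benzyloxy groups, reduction frees only the C1 and C4 oxygens, these are acylated one after the other, and all benzyl groups are removed at the end.
- The single stereocentre (S, side chain) is bought as ethyl (S)-3-hydroxybutanoate and no bond to it is broken.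

Key step: step 3

**Route**

Step 1
Reactants: 1 1-(benzyloxy)-4-iodobenzene; 2 diethyl squarate (3,4-diethoxycyclobut-3-ene-1,2-dione)
Product: 5 3-[4-(benzyloxy)phenyl]-4-ethoxycyclobut-3-ene-1,2-dione, via 4-(benzyloxy)phenyllithium 3 (not isolated), via lithium alkoxide adduct 4 (not isolated)
Conditions: 1, n-BuLi, THF, −78 °C; cannulate into 2, THF, −78 °C; (CF3CO)2O, −78 °C; aq. NH4Cl
Reagents that add atoms: none
Why: Iodine–lithium exchange gives the aryllithium, which adds 1,2 to one squarate carbonyl (inverse addition at −78 °C limits double addition); O-trifluoroacetylation of the tertiary alkoxide then triggers ionisation and loss of ethanol on aqueous work-up, the standard conversion of squarate esters into 3-aryl-4-alkoxycyclobutenediones.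

Step 2
Reactants: 6 ethoxyacetylene; 1 1-(benzyloxy)-4-iodobenzene
Product: 9 1-(benzyloxy)-4-(ethoxyethynyl)benzene, via lithium ethoxyacetylide 7 (not isolated), via ethoxyethynylzinc chloride 8 (not isolated)
Conditions: 6, n-BuLi, THF, −78 °C; ZnCl2, −78 to 0 °C; 1, Pd(PPh3)4 (5 mol %), THF, rt; chromatography on basic Al2O3
Reagents that add atoms: none
Why: Deprotonation, transmetalation to zinc and Negishi coupling with the aryl iodide under zerovalent palladium is an established route to aryl ynol ethers; it keeps the acid-sensitive ethoxyalkyne away from copper salts and amine hydrohalides.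

Step 3
Reactants: 5 3-[4-(benzyloxy)phenyl]-4-ethoxycyclobut-3-ene-1,2-dione; 9 1-(benzyloxy)-4-(ethoxyethynyl)benzene
Product: 12 2,5-bis[4-(benzyloxy)phenyl]-3,6-diethoxycyclohexa-2,5-diene-1,4-dione, via chloro maleoylcobalt complex 10 (not isolated), via cationic maleoylcobalt complex 11 (not isolated)
Conditions: 5, CoCl(PPh3)3 (1.05 equiv), toluene, rt; hexane, decant; AgBF4 (1.0 equiv), MeCN, rt, filter off AgCl; 9 (1.5 equiv), MeCN, 60 °C
Reagents that add atoms: none
Why: Monovalent cobalt adds oxidatively across the strained C1–C4 bond between the two carbonyl carbons of 5 to give the five-membered trivalent-cobalt maleoyl complex 10; AgBF4 removes chloride, and in the acetonitrile complex 11 the ynol ether displaces a nitrile and inserts into the Co–C1 acyl bond so that C1 bonds to the aryl-bearing alkyne carbon C6, after which C–C reductive elimination joins C4 to the ethoxy-bearing C5. The closest known reaction type is the synthesis of quinones from cyclobutenediones and alkynes through maleoylcobalt and phthaloylcobalt complexes, a metal-mediated formal [4+2] annulation, applied here to an aryl ynol ether. The central six-membered ring is closed in the reductive elimination, by contraction of the seven-membered cobaltacycle with release of monovalent cobalt, and no other ring forms. No stereocentre is created. The step needs head-to-tail orientation (2,5- rather than 2,6-diethoxy): the nucleophilic carbon of the ynol ether is C6, and the more electrophilic acyl carbon is C1, which lies next to the ethoxy-bearing C2 and is not deactivated as a vinylogous ester the way C4 is, so the electronic match should favour the required isomer, although this is expected and not assured. Filtering off AgCl before 9 is added keeps free silver ion away from the ynol ether, and 60 °C stays below the temperature at which ethyl ynol ethers fragment to ketenes.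

Step 4
Reactants: 12 2,5-bis[4-(benzyloxy)phenyl]-3,6-diethoxycyclohexa-2,5-diene-1,4-dione
Product: 13 2,5-bis[4-(benzyloxy)phenyl]-3,6-dihydroxycyclohexa-2,5-diene-1,4-dione
Conditions: 2 M NaOH, 1,4-dioxane–H2O, 70 °C, argon; then 2 M HCl
Reagents that add atoms: sodium hydroxide, [Na+].[OH-]
Why: Each ethoxy group is the alkoxy part of a vinylogous ester, so hydroxide adds at C2 and C5 and expels ethoxide (addition–elimination, saponification of an alkoxyquinone); the dianion formed resists further attack and the benzyl aryl ethers are inert.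

Step 5
Reactants: 13 2,5-bis[4-(benzyloxy)phenyl]-3,6-dihydroxycyclohexa-2,5-diene-1,4-dione
Product: 14 2,5-bis(benzyloxy)-3,6-bis[4-(benzyloxy)phenyl]cyclohexa-2,5-diene-1,4-dione
Conditions: BnBr, Ag2O, DMF, rt, dark
Reagents that add atoms: benzyl bromide, BrCc1ccccc1
Why: Ag2O-mediated O-alkylation of the two vinylogous acid hydroxyls (Williamson-type etherification without strong base) gives the bis(benzyl enol ether), which fixes the C1 and C4 oxygens as the quinone carbonyls and puts hydrogenolysable groups on the C2 and C5 oxygens.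

Step 6
Reactants: 14 2,5-bis(benzyloxy)-3,6-bis[4-(benzyloxy)phenyl]cyclohexa-2,5-diene-1,4-dione; 15 3-phenylpropanoyl chloride
Product: 17 2,5-bis(benzyloxy)-3,6-bis[4-(benzyloxy)phenyl]-4-hydroxyphenyl 3-phenylpropanoate, via hydroquinone 16 (not isolated)
Conditions: Na2S2O4, THF–H2O, rt; extract under argon, dry; 15 (1.0 equiv, slow addition), pyridine, DMAP (cat.), CH2Cl2, −20 °C
Reagents that add atoms: none
Why: Dithionite reduces the quinone to the hydroquinone, whose two free phenols (on C1 and C4) are equivalent by symmetry, so acylation with one equivalent of acid chloride can give only one mono-ester; mono- against bis-acylation rests on stoichiometry alone, and unreacted diol (recovered as 14 after air oxidation) and diester are separated and recycled.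

Step 7
Reactants: 18 ethyl (S)-3-hydroxybutanoate
Product: 19 ethyl (S)-3-(benzyloxy)butanoate
Conditions: BnOC(=NH)CCl3, TfOH (cat.), CH2Cl2–cyclohexane, 0 °C to rt
Reagents that add atoms: benzyl 2,2,2-trichloroacetimidate, ClC(Cl)(Cl)C(=N)OCc1ccccc1
Why: Acid-catalysed trichloroacetimidate benzylation avoids the alkoxide that would cause retro-aldol cleavage or β-elimination; the C–O bond at the stereocentre is not broken, so the S configuration is kept.

Step 8
Reactants: 19 ethyl (S)-3-(benzyloxy)butanoate
Product: 20 (S)-3-(benzyloxy)butanoic acid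
Conditions: LiOH, THF–H2O, 0 °C to rt; then 1 M HCl
Reagents that add atoms: lithium hydroxide, [Li+].[OH-]
Why: Ester saponification under mild conditions; the stereocentre is β to the carbonyl and carries no acidic hydrogen, so it cannot epimerise, and the low temperature avoids elimination of benzyl alcohol.

Step 9
Reactants: 17 2,5-bis(benzyloxy)-3,6-bis[4-(benzyloxy)phenyl]-4-hydroxyphenyl 3-phenylpropanoate; 20 (S)-3-(benzyloxy)butanoic acid
Product: 21 2,5-bis(benzyloxy)-3,6-bis[4-(benzyloxy)phenyl]-4-[(3-phenylpropanoyl)oxy]phenyl (S)-3-(benzyloxy)butanoate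
Conditions: DIC, DMAP (cat.), CH2Cl2, 0 °C to rt
Reagents that add atoms: none
Why: Steglich esterification acylates the one remaining phenol (on C1); every other oxygen is benzylated, so there is no site-selectivity question and no neighbouring hydroxyl to which an acyl group could migrate.

Step 10
Reactants: 21 2,5-bis(benzyloxy)-3,6-bis[4-(benzyloxy)phenyl]-4-[(3-phenylpropanoyl)oxy]phenyl (S)-3-(benzyloxy)butanoate
Product: 22 2,5-dihydroxy-3,6-bis(4-hydroxyphenyl)-4-[(3-phenylpropanoyl)oxy]phenyl (S)-3-hydroxybutanoate
Conditions: H2 (1 atm), 10% Pd/C, EtOAc–THF, rt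
Reagents that add atoms: none
Why: Hydrogenolysis over palladium on carbon cleaves the four aryl benzyl ethers and the secondary alkyl benzyl ether, while the aryl alkanoate esters, the arene rings and the stereocentre are inert; a neutral aprotic medium and prompt isolation under argon limit acyl migration to the freed neighbouring phenols and air oxidation of the central ring.

**Compound list**

1 | 1-(benzyloxy)-4-iodobenzene | Ic1ccc(OCc2ccccc2)cc1 | starting material
2 | diethyl squarate (3,4-diethoxycyclobut-3-ene-1,2-dione) | CCOC1=C(OCC)C(=O)C1=O | starting material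
3 | 4-(benzyloxy)phenyllithium | [Li]c1ccc(OCc2ccccc2)cc1 | intermediate
4 | lithium 1-[4-(benzyloxy)phenyl]-2,3-diethoxy-4-oxocyclobut-2-en-1-olate (racemic) | CCOC1=C(OCC)C([O-])(c2ccc(OCc3ccccc3)cc2)C1=O.[Li+] | intermediate
5 | 3-[4-(benzyloxy)phenyl]-4-ethoxycyclobut-3-ene-1,2-dione | CCOC1=C(c2ccc(OCc3ccccc3)cc2)C(=O)C1=O | intermediate
6 | ethoxyacetylene | CCOC#C | starting material
7 | lithium ethoxyacetylide | CCOC#C[Li] | intermediate
8 | ethoxyethynylzinc chloride | CCOC#C[Zn]Cl | intermediate
9 | 1-(benzyloxy)-4-(ethoxyethynyl)benzene | CCOC#Cc1ccc(OCc2ccccc2)cc1 | intermediate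
10 | chloro{2-[4-(benzyloxy)phenyl]-3-ethoxy-1,4-dioxobut-2-ene-1,4-diyl}bis(triphenylphosphine)cobalt (trivalent cobalt, five-membered metallacycle) | CCOC1=C(c2ccc(OCc3ccccc3)cc2)C(=O)[Co-2](Cl)([P+](c2ccccc2)(c2ccccc2)c2ccccc2)([P+](c2ccccc2)(c2ccccc2)c2ccccc2)C1=O | intermediate
11 | bis(acetonitrile){2-[4-(benzyloxy)phenyl]-3-ethoxy-1,4-dioxobut-2-ene-1,4-diyl}bis(triphenylphosphine)cobalt tetrafluoroborate | CCOC1=C(c2ccc(OCc3ccccc3)cc2)C(=O)[Co-3]([N+]#CC)([N+]#CC)([P+](c2ccccc2)(c2ccccc2)c2ccccc2)([P+](c2ccccc2)(c2ccccc2)c2ccccc2)C1=O.F[B-](F)(F)F | intermediate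
12 | 2,5-bis[4-(benzyloxy)phenyl]-3,6-diethoxycyclohexa-2,5-diene-1,4-dione | CCOC1=C(c2ccc(OCc3ccccc3)cc2)C(=O)C(OCC)=C(c2ccc(OCc3ccccc3)cc2)C1=O | intermediate
13 | 2,5-bis[4-(benzyloxy)phenyl]-3,6-dihydroxycyclohexa-2,5-diene-1,4-dione | OC1=C(c2ccc(OCc3ccccc3)cc2)C(=O)C(O)=C(c2ccc(OCc3ccccc3)cc2)C1=O | intermediate
14 | 2,5-bis(benzyloxy)-3,6-bis[4-(benzyloxy)phenyl]cyclohexa-2,5-diene-1,4-dione | O=C1C(OCc2ccccc2)=C(c2ccc(OCc3ccccc3)cc2)C(=O)C(OCc2ccccc2)=C1c1ccc(OCc2ccccc2)cc1 | intermediate
15 | 3-phenylpropanoyl chloride | O=C(Cl)CCc1ccccc1 | starting material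
16 | 2,5-bis(benzyloxy)-3,6-bis[4-(benzyloxy)phenyl]benzene-1,4-diol | Oc1c(OCc2ccccc2)c(-c2ccc(OCc3ccccc3)cc2)c(O)c(OCc2ccccc2)c1-c1ccc(OCc2ccccc2)cc1 | intermediate
17 | 2,5-bis(benzyloxy)-3,6-bis[4-(benzyloxy)phenyl]-4-hydroxyphenyl 3-phenylpropanoate | O=C(CCc1ccccc1)Oc1c(OCc2ccccc2)c(-c2ccc(OCc3ccccc3)cc2)c(O)c(OCc2ccccc2)c1-c1ccc(OCc2ccccc2)cc1 | intermediate
18 | ethyl (S)-3-hydroxybutanoate | C[C@H](O)CC(=O)OCC | starting material
19 | ethyl (S)-3-(benzyloxy)butanoate | C[C@H](OCc1ccccc1)CC(=O)OCC | intermediate
20 | (S)-3-(benzyloxy)butanoic acid | C[C@H](OCc1ccccc1)CC(=O)O | intermediate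
21 | 2,5-bis(benzyloxy)-3,6-bis[4-(benzyloxy)phenyl]-4-[(3-phenylpropanoyl)oxy]phenyl (S)-3-(benzyloxy)butanoate | C[C@H](OCc1ccccc1)CC(=O)Oc1c(OCc2ccccc2)c(-c2ccc(OCc3ccccc3)cc2)c(OC(=O)CCc2ccccc2)c(OCc2ccccc2)c1-c1ccc(OCc2ccccc2)cc1 | intermediate
22 | 2,5-dihydroxy-3,6-bis(4-hydroxyphenyl)-4-[(3-phenylpropanoyl)oxy]phenyl (S)-3-hydroxybutanoate | C[C@H](O)CC(=O)Oc1c(O)c(-c2ccc(O)cc2)c(OC(=O)CCc2ccccc2)c(O)c1-c1ccc(O)cc1 | target

**Count and risks**

Total step count: 10. Longest linear sequence: 7 steps (step 1, then 3, 4, 5, 6, 9, 10).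

Steps most likely to fail:

1. Step 3. The ynol ether may insert with the opposite orientation, which would place the two ethoxy groups 2,6 and lead to a meta-terphenyl, or it may be hydrated or oligomerised by the cationic cobalt species before it inserts. The fallback gives up the annulation and builds the same quinone by cross-coupling. It sets out from 1, which is converted (n-BuLi, THF, −78 °C; B(OiPr)3; aq. HCl) into 4-(benzyloxy)phenylboronic acid F1. Commercial tetrabromo-1,4-benzoquinone is treated with NaOEt in EtOH to give 2,5-dibromo-3,6-diethoxycyclohexa-2,5-diene-1,4-dione F2, in which the para arrangement of the two bromines is fixed. A twofold Suzuki–Miyaura coupling of F2 with F1 (Pd(PPh3)4, K2CO3, 1,4-dioxane, 90 °C) should then give 12, where the route is rejoined.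

2. Step 6. Acylation of the symmetric hydroquinone is controlled by stoichiometry only, so over-acylation to the diester and unreacted diol will compete, and the hydroquinone may re-oxidise in air before it is acylated. The fallback sets out from quinone 14 and uses a carbene-catalysed redox esterification with 3-phenylpropanal (1,3-dimesitylimidazolium chloride (cat.), DBU, THF, rt). The Breslow intermediate is oxidised by the quinone, and the acyl azolium formed is captured by the hydroquinone monoanion it has just produced, so each quinone should take up one acyl group and one hydride. This comes back to the route at 17 without any new compound.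

3. Step 5. Alkylation of the ambident hydroxyquinone may go in part on the carbonyl-type oxygen to give ortho-quinone ethers, or stall after one benzyl group because the dihydroxyquinone is poorly soluble. The fallback sets out from 13 and avoids benzylation altogether. The four ring oxygens of 13 are equivalent by tautomerism, so esters placed on the two hydroxyl oxygens end up para to each other, each next to a carbonyl that becomes a free hydroxyl on reduction. Acylation of 13 with 15 (1 equiv, Et3N, THF, −20 °C; again stoichiometry-controlled) should give 2,5-bis[4-(benzyloxy)phenyl]-4-hydroxy-3,6-dioxocyclohexa-1,4-dien-1-yl 3-phenylpropanoate F3. Coupling with 20 (DIC, DMAP (cat.), CH2Cl2) should then give 2,5-bis[4-(benzyloxy)phenyl]-3,6-dioxo-4-[(3-phenylpropanoyl)oxy]cyclohexa-1,4-dien-1-yl (S)-3-(benzyloxy)butanoate F4. Hydrogenation of F4 (H2, 10% Pd/C, EtOAc) reduces the quinone to the hydroquinone and cleaves the three benzyl ethers, which comes back to the route at 22.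

**Further compounds**

F1 | step 3 | 4-(benzyloxy)phenylboronic acid | OB(O)c1ccc(OCc2ccccc2)cc1
F2 | step 3 | 2,5-dibromo-3,6-diethoxycyclohexa-2,5-diene-1,4-dione | CCOC1=C(Br)C(=O)C(OCC)=C(Br)C1=O
F0 | step 6 | none | none
F3 | step 5 | 2,5-bis[4-(benzyloxy)phenyl]-4-hydroxy-3,6-dioxocyclohexa-1,4-dien-1-yl 3-phenylpropanoate | O=C(CCc1ccccc1)OC1=C(c2ccc(OCc3ccccc3)cc2)C(=O)C(O)=C(c2ccc(OCc3ccccc3)cc2)C1=O
F4 | step 5 | 2,5-bis[4-(benzyloxy)phenyl]-3,6-dioxo-4-[(3-phenylpropanoyl)oxy]cyclohexa-1,4-dien-1-yl (S)-3-(benzyloxy)butanoate | C[C@H](OCc1ccccc1)CC(=O)OC1=C(c2ccc(OCc3ccccc3)cc2)C(=O)C(OC(=O)CCc2ccccc2)=C(c2ccc(OCc3ccccc3)cc2)C1=O
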